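**Counting turnovers.** I started with an easy step on the dusk, winter and summer flasks, which start with the same c(free catalyst) and differ in substrate: product over catalyst charged, the turnover number.

| flask | substrate | free catalyst | time |
|---|---|---|---|
| dusk | 0.500 M | 0.0250 M |  |
| winter | 0.250 M | 0.0250 M |  |
| autumn | 0.500 M | 0.0750 M |  |
| summer | 1.50 M | 0.0250 M |  |
| dawn | 0.250 M | 0.0750 M | 12 h |

- dusk run (time / h: [product] / M): 1.7: 0.1403; 3.4: 0.1501; 5.1: 0.1543; 6.9: 0.1591; 8.6: 0.1648; 10: 0.1652; 12: 0.1638
- winter run (time / h: [product] / M): 1.7: 0.0673; 3.4: 0.0732; 5.1: 0.0809; 6.9: 0.0859; 8.6: 0.0810; 10: 0.0840; 12: 0.0848
- autumn run (time / h: [product] / M): 1.7: 0.3577; 3.4: 0.3650; 5.1: 0.3662; 6.9: 0.3691; 8.6: 0.3719; 10: 0.3695; 12: 0.3687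
- summer run (time / h: [product] / M): 1.7: 0.3678; 3.4: 0.4261; 5.1: 0.4550; 6.9: 0.4674; 8.6: 0.4787; 10: 0.4864; 12: 0.4880

(readings scatter by 0.002 M)

- the power of [substrate] that the first rate follows, about the charge of the dusk run; measure it at two percent of substrate made into product (one fixed amount of product, the same in the runs compared)
- the power of [free catalyst] that the first rate follows, about the charge of the dusk run; measure it at two percent of substrate made into product
- product in the dawn run at 12 h, as a share of the substrate charged

- Overall: substrate -> product, with free catalyst as catalyst.
- Constant volume, constant temperature.
- The analysis sees a species whether free or bound.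
- An order is taken over about fifteen percent of the charge, up and down.

**The count.** At 12 h the count stood at 6.55 in dusk, 3.39 in winter and 19.5 in summer, so in these flasks it followed the substrate charge. Autumn, with dusk's substrate charge, went further than dusk. An equilibrium does not shift with a catalyst, so I read the stop as catalyst being lost.

**The reach.** I took the natural logarithm of substrate charged over substrate left at 12 h, the substrate left being the charge minus the product. Dusk gave 0.397, winter 0.414, summer 0.394 and autumn 1.34. I called this number the reach. Among dusk, winter and summer it barely moved across a factor of 6.00 in substrate, so I gave dawn, which has autumn's catalyst charge, autumn's reach, which means a share of 73.7%.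

**The life.** The first reading shows how fast the reach is used. Dusk had 0.170 of its reach at 12 h still to go at 1.7 h, and autumn 0.0602. I assumed a loss second order in free catalyst and a rate that goes with its square, which makes this share fall as one over (one plus t over life). That gave dusk a life of 0.349 h and autumn 0.109 h, shorter than dusk's. For dusk at 3.4 h this form predicts 0.0931, and the reading gives 0.101. The first readings come after these lives, so the time before the first reading is the part to watch.

**The order.** The early pace is reach over life, so autumn should start 10.8 times faster than dusk. Over that span of catalyst this means an order of 2.17, a figure that rests on the form I assumed. I left the substrate order open. The forecast gave an order of 0.85 in substrate, 1.1 in free catalyst and a share of 74.5% for dawn, saying “the order in catalyst is slightly above one”, so it differed from my order and stood close to my share.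

**The result.** Dawn gave 73.9%, a reach of 1.34. The orders came to 0.88 in substrate and 2.4 in free catalyst, and autumn's rate over dusk's, at equal product, was 11.

    free catalyst + substrate ⇌ catalyst-substrate complex, settled at all times (0.2740 M⁻¹)
    catalyst-substrate complex + free catalyst → product + 2 free catalyst (6552 M⁻¹ h⁻¹)
    free catalyst + impurity → spent catalyst
    2 free catalyst → 2 spent catalyst (47.16 M⁻¹ h⁻¹)

**The stop.** Without the step that turns two free catalyst into two spent catalyst, dawn reaches 100%, so that step stops it. Without the impurity, dawn reaches 75.3%, a reach of 1.40, so the impurity is not what stops it.

Readings and results are calculated for substances that don't exist, noise included.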